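The synthesis rests on forging C3–C4 of the isoflavan while setting C3. It exploits the fact that the 2'-oxygen of ring B, needed in the target only as the chromene oxygen, lies 1,5 to C4 (O2'–C2'–C1'–C3–C4). The precursor is therefore a ring B methyl aryldiazoacetate whose 2'-oxygen carries the protected ring A benzyl group, a temporary 2'-O–C4 ether. One enantioselective rhodium carbenoid insertion into C4–H forms C3–C4, a cis-dihydrobenzofuran ring and both stereocentres. Pyran closure to a cis-pterocarpan, hydrogenolysis of the tether bond (erasing C4 chirality, freeing 2'-OH), chromene annulation and acetal removal finish the route.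

Key step: step 10

Numbering: C2, C3, C4, C4a–C8a and the primed ring B positions refer to the isoflavan skeleton of the target, which is (3R).

Assumption: Rh2(S-PTTL)4 is expected to give the (2R,3S) key-step ester, by analogy with its sense of induction on simpler 2-(benzyloxy)phenyl diazoacetates; if the sense were reversed on this substrate, Rh2(R-PTTL)4 from D-tert-leucine would be used with no other change.

Step 1
Reactants: 1 2,4-dihydroxyphenylacetic acid
Product: 2 6-hydroxybenzofuran-2(3H)-one
Conditions: p-TsOH·H2O (cat.), toluene–1,4-dioxane, reflux, azeotropic removal of water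
Reagents that add atoms: none
Why: Acid-catalysed lactonisation (intramolecular Fischer esterification) is favoured for the ortho-hydroxy acid because only the 2-OH can reach the carboxyl group in a five-membered ring, so the 4-OH is left as the single free phenol.

Step 2
Reactants: 2 6-hydroxybenzofuran-2(3H)-one
Product: 3 6-(methoxymethoxy)benzofuran-2(3H)-one
Conditions: MOMCl (1.2 equiv), i-Pr2NEt, CH2Cl2, 0 °C to rt
Reagents that add atoms: chloromethyl methyl ether (MOMCl), COCCl
Why: O-Alkylation of the one free phenol with the highly reactive chloromethyl ether under a hindered amine base (Williamson-type acetal formation) proceeds at low temperature without opening the aryl lactone, and the resulting MOM ether withstands all later basic, reductive, hydrogenolytic and thermal steps.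

Step 3
Reactants: 3 6-(methoxymethoxy)benzofuran-2(3H)-one
Product: 4 methyl 2-[2-hydroxy-4-(methoxymethoxy)phenyl]acetate
Conditions: NaOMe (0.2 equiv), MeOH, 0 °C to rt; NH4Cl quench
Reagents that add atoms: methanol, CO
Why: Methoxide-catalysed transesterification opens the aryl lactone, whose phenoxide is a good leaving group, in a large excess of methanol, which releases exactly the 2-OH that will carry the tether while the 4-oxygen stays protected.

Step 4
Reactants: 5 2,4,6-trihydroxybenzaldehyde
Product: 6 2,6-dihydroxy-4-(methoxymethoxy)benzaldehyde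
Conditions: MOMCl (1.0 equiv), i-Pr2NEt (1.05 equiv), THF, −10 to 0 °C
Reagents that add atoms: chloromethyl methyl ether (MOMCl), COCCl
Why: In this regioselective Williamson-type O-alkylation the 4-OH, para to the formyl group and not hydrogen-bonded to it, is the most acidic hydroxyl, so one equivalent of amine base and one of MOMCl should cap it while the two chelated ortho hydroxyls remain.

Step 5
Reactants: 6 2,6-dihydroxy-4-(methoxymethoxy)benzaldehyde
Product: 7 2-hydroxy-6-methoxy-4-(methoxymethoxy)benzaldehyde
Conditions: MeI (1.05 equiv), K2CO3 (1.1 equiv), acetone, rt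
Reagents that add atoms: iodomethane, CI
Why: Mono-O-methylation (Williamson ether synthesis) is self-limiting because, once one ortho hydroxyl is alkylated, the other is held in a strong hydrogen bond to the carbonyl oxygen and reacts much more slowly with one equivalent of iodomethane at room temperature.

Step 6
Reactants: 7 2-hydroxy-6-methoxy-4-(methoxymethoxy)benzaldehyde
Product: 8 2-(allyloxy)-6-methoxy-4-(methoxymethoxy)benzaldehyde
Conditions: allyl bromide (1.5 equiv), K2CO3, DMF, 60 °C
Reagents that add atoms: allyl bromide, C=CCBr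
Why: Williamson etherification of the remaining chelated phenol with an excess of the reactive primary allylic bromide in a polar aprotic solvent at moderate heat is routine, and allyl is the smallest group that can later be removed with zerovalent palladium without acid, strong base or hydrogen.

Step 7
Reactants: 8 2-(allyloxy)-6-methoxy-4-(methoxymethoxy)benzaldehyde
Product: 9 [2-(allyloxy)-6-methoxy-4-(methoxymethoxy)phenyl]methanol
Conditions: NaBH4, MeOH–THF, 0 °C; neutral aqueous work-up
Reagents that add atoms: none
Why: Sodium borohydride reduces the aldehyde chemoselectively to the primary benzylic alcohol (carbonyl hydride reduction), and a neutral work-up avoids ionisation of this electron-rich benzyl alcohol.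

Step 8
Reactants: 4 methyl 2-[2-hydroxy-4-(methoxymethoxy)phenyl]acetate; 9 [2-(allyloxy)-6-methoxy-4-(methoxymethoxy)phenyl]methanol
Product: 10 methyl 2-[2-{[2-(allyloxy)-6-methoxy-4-(methoxymethoxy)phenyl]methoxy}-4-(methoxymethoxy)phenyl]acetate
Conditions: PPh3, diisopropyl azodicarboxylate (DIAD), THF, 0 °C to rt
Reagents that add atoms: none
Why: Mitsunobu etherification couples the phenol, an adequately acidic pronucleophile, with the primary benzylic alcohol by SN2 displacement of its oxyphosphonium ion at low temperature, which forms the tether without an isolable, unstable trialkoxybenzyl halide and leaves the methyl ester untouched.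

Step 9
Reactants: 10 methyl 2-[2-{[2-(allyloxy)-6-methoxy-4-(methoxymethoxy)phenyl]methoxy}-4-(methoxymethoxy)phenyl]acetate
Product: 11 methyl 2-diazo-2-[2-{[2-(allyloxy)-6-methoxy-4-(methoxymethoxy)phenyl]methoxy}-4-(methoxymethoxy)phenyl]acetate
Conditions: 4-acetamidobenzenesulfonyl azide (p-ABSA), DBU, MeCN, 0 °C to rt
Reagents that add atoms: 4-acetamidobenzenesulfonyl azide, CC(=O)Nc1ccc(cc1)S(=O)(=O)N=[N+]=[N-]
Why: Regitz diazo transfer works on arylacetates because DBU reversibly forms the aryl-stabilised ester enolate, which attacks the terminal nitrogen of the sulfonyl azide and then loses the sulfonamide, and no other C–H in the molecule is acidic enough to compete.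

Step 10
Reactants: 11 methyl 2-diazo-2-[2-{[2-(allyloxy)-6-methoxy-4-(methoxymethoxy)phenyl]methoxy}-4-(methoxymethoxy)phenyl]acetate
Product: 12 methyl (2R,3S)-2-[2-(allyloxy)-6-methoxy-4-(methoxymethoxy)phenyl]-6-(methoxymethoxy)-2,3-dihydrobenzofuran-3-carboxylate (cis)
Conditions: Rh2(S-PTTL)4 [dirhodium tetrakis(N-phthaloyl-(S)-tert-leucinate)] (2 mol %), toluene (ca. 0.03 M), 4 Å MS, −60 °C, warming to −40 °C only if needed; filtration through neutral alumina
Reagents that add atoms: none
Why: Rh2(S-PTTL)4, a divalent rhodium tetracarboxylate, expels N2 from the diazo ester to give a donor/acceptor rhodium carbenoid at C3, which takes up one benzylic C4–H bond in a concerted but asynchronous, hydride-transfer-like three-centre insertion that forms C3–C4 and returns the catalyst. The closest known reaction type is the dirhodium tetracarboxylate-catalysed enantioselective intramolecular 1,5 C–H insertion of methyl 2-(2-benzyloxyphenyl)-2-diazoacetates, which gives cis-2-aryl-2,3-dihydrobenzofuran-3-carboxylates. The one new ring, the dihydrofuran O2'–C2'–C1'–C3–C4, closes by C–C bond formation in a 1,5 insertion through a five-membered transition state, the carbenoid carbon and the OCH2Ar carbon being held together by the ortho ether tether. C3 (S in 12, which becomes the 3R centre of the target once substituent priorities change) is controlled by the catalyst, whose four N-phthaloyl-(S)-tert-leucinate ligands leave one carbenoid face open, and C4 (R) by the compact insertion geometry, in which the aryl group on C4 avoids the ligand wall and so ends cis to the ester under kinetic control. The step needs site selectivity for C4–H over the allyl alkene, the methoxy and MOM C–H bonds and the ring A pi system, and the substrate secures it: C4–H is the only C–H bond that can close a five-membered ring, it is made hydridic by the ether oxygen and the ortho and para oxygens of ring A, both ring A ortho positions are blocked, and every other candidate would need a ring of eight or more atoms.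

Step 11
Reactants: 12 methyl (2R,3S)-2-[2-(allyloxy)-6-methoxy-4-(methoxymethoxy)phenyl]-6-(methoxymethoxy)-2,3-dihydrobenzofuran-3-carboxylate
Product: 13 [(2R,3R)-2-[2-(allyloxy)-6-methoxy-4-(methoxymethoxy)phenyl]-6-(methoxymethoxy)-2,3-dihydrobenzofuran-3-yl]methanol (cis)
Conditions: LiAlH4, THF, −40 to 0 °C; aq. sodium potassium tartrate work-up
Reagents that add atoms: none
Why: Ester reduction by LiAlH4 (hydride addition, loss of methoxide and a second hydride addition) is faster than enolisation at low temperature, so the C3 configuration and the cis relationship are carried into the alcohol (the C3 descriptor changes from S to R only through a change of priorities), and the allyl, MOM and benzylic ether groups are inert to hydride.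

Step 12
Reactants: 13 [(2R,3R)-2-[2-(allyloxy)-6-methoxy-4-(methoxymethoxy)phenyl]-6-(methoxymethoxy)-2,3-dihydrobenzofuran-3-yl]methanol
Product: 14 2-[(2R,3R)-3-(hydroxymethyl)-6-(methoxymethoxy)-2,3-dihydrobenzofuran-2-yl]-3-methoxy-5-(methoxymethoxy)phenol (cis)
Conditions: Pd(PPh3)4 (5 mol %), morpholine, degassed THF, rt
Reagents that add atoms: none
Why: Tsuji–Trost deallylation: zerovalent palladium ionises the allyl aryl ether to a pi-allyl complex and the phenoxide, and morpholine captures the allyl unit irreversibly under nearly neutral conditions that spare the MOM acetals, the primary alcohol and the acid-sensitive C4–O2' bond.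

Step 13
Reactants: 14 2-[(2R,3R)-3-(hydroxymethyl)-6-(methoxymethoxy)-2,3-dihydrobenzofuran-2-yl]-3-methoxy-5-(methoxymethoxy)phenol
Product: 15 (6aR,11aR)-1-methoxy-3,9-bis(methoxymethoxy)pterocarpan, i.e. the cis-fused 6a,11a-dihydro-6H-benzofuro[3,2-c]chromene
Conditions: PPh3, DIAD, THF (0.02 M), 0 °C to rt
Reagents that add atoms: none
Why: Intramolecular Mitsunobu etherification closes the pyran ring by 6-exo-tet attack of the ring A phenol on the activated primary carbon C2, a closure that the cis arrangement of aryl and CH2OH on the dihydrofuran makes strain-free and that touches neither stereocentre.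

Step 14
Reactants: 15 (6aR,11aR)-1-methoxy-3,9-bis(methoxymethoxy)pterocarpan
Product: 16 2-[(3R)-5-methoxy-7-(methoxymethoxy)chroman-3-yl]-5-(methoxymethoxy)phenol
Conditions: H2 (1 atm), 10% Pd/C, EtOAc–EtOH, rt
Reagents that add atoms: none
Why: Catalytic hydrogenolysis cleaves the C4–O2' bond, a benzylic aryl ether activated by the three oxygen donors of ring A (the classical opening of a pterocarpan to a 2'-hydroxyisoflavan), which turns C4 into a methylene group, leaves C3 untouched because it is not part of the bond broken, and spares the MOM ethers and the non-benzylic C2–O1 bond.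

Step 15
Reactants: 16 2-[(3R)-5-methoxy-7-(methoxymethoxy)chroman-3-yl]-5-(methoxymethoxy)phenol; 17 3-chloro-3-methylbut-1-yne
Product: 18 (3R)-5-methoxy-7-(methoxymethoxy)-3-{4-(methoxymethoxy)-2-[(2-methylbut-3-yn-2-yl)oxy]phenyl}chromane
Conditions: DBU, CuCl2·2H2O (1 mol %), MeCN, 0 °C
Reagents that add atoms: none
Why: Copper-catalysed O-propargylation of the phenol with the tertiary propargylic chloride (substitution through a copper acetylide-derived electrophile) is insensitive to the ortho branching of the phenol, and the 2'-OH is the only free hydroxyl in the molecule.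

Step 16
Reactants: 18 (3R)-5-methoxy-7-(methoxymethoxy)-3-{4-(methoxymethoxy)-2-[(2-methylbut-3-yn-2-yl)oxy]phenyl}chromane
Product: 19 8-[(3R)-5-methoxy-7-(methoxymethoxy)chroman-3-yl]-5-(methoxymethoxy)-2,2-dimethyl-2H-chromene
Conditions: o-xylene, 140 °C
Reagents that add atoms: none
Why: Heating triggers an aromatic propargyl Claisen rearrangement to C3', the only unsubstituted ortho position, followed in the same thermal cascade by enolisation, 1,5-hydrogen shift and oxa-6π electrocyclisation, which gives the 2,2-dimethyl-2H-chromene with the regiochemistry fixed by the substitution pattern.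

Step 17
Reactants: 19 8-[(3R)-5-methoxy-7-(methoxymethoxy)chroman-3-yl]-5-(methoxymethoxy)-2,2-dimethyl-2H-chromene
Product: 20 8-[(3R)-7-hydroxy-5-methoxychroman-3-yl]-2,2-dimethyl-2H-chromen-5-ol (target)
Conditions: HCl (2 M) in MeOH–THF, 40 °C, degassed
Reagents that add atoms: none
Why: Acid-catalysed acetal exchange with methanol removes both aryl MOM groups under mild conditions that electron-rich isoflavans and 2,2-dimethylchromenes are known to tolerate, and C3, which carries no acidic or ionisable substituent, keeps its configuration.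

Compound list

1 | 2,4-dihydroxyphenylacetic acid | OC(=O)Cc1ccc(O)cc1O | starting material
2 | 6-hydroxybenzofuran-2(3H)-one | O=C1Cc2ccc(O)cc2O1 | intermediate
3 | 6-(methoxymethoxy)benzofuran-2(3H)-one | COCOc1ccc2CC(=O)Oc2c1 | intermediate
4 | methyl 2-[2-hydroxy-4-(methoxymethoxy)phenyl]acetate | COC(=O)Cc1ccc(OCOC)cc1O | intermediate
5 | 2,4,6-trihydroxybenzaldehyde | O=Cc1c(O)cc(O)cc1O | starting material
6 | 2,6-dihydroxy-4-(methoxymethoxy)benzaldehyde | COCOc1cc(O)c(C=O)c(O)c1 | intermediate
7 | 2-hydroxy-6-methoxy-4-(methoxymethoxy)benzaldehyde | COCOc1cc(O)c(C=O)c(OC)c1 | intermediate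
8 | 2-(allyloxy)-6-methoxy-4-(methoxymethoxy)benzaldehyde | C=CCOc1cc(OCOC)cc(OC)c1C=O | intermediate
9 | [2-(allyloxy)-6-methoxy-4-(methoxymethoxy)phenyl]methanol | C=CCOc1cc(OCOC)cc(OC)c1CO | intermediate
10 | methyl 2-[2-{[2-(allyloxy)-6-methoxy-4-(methoxymethoxy)phenyl]methoxy}-4-(methoxymethoxy)phenyl]acetate | COC(=O)Cc1ccc(OCOC)cc1OCc1c(OC)cc(OCOC)cc1OCC=C | intermediate
11 | methyl 2-diazo-2-[2-{[2-(allyloxy)-6-methoxy-4-(methoxymethoxy)phenyl]methoxy}-4-(methoxymethoxy)phenyl]acetate | COC(=O)C(=[N+]=[N-])c1ccc(OCOC)cc1OCc1c(OC)cc(OCOC)cc1OCC=C | intermediate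
12 | methyl (2R,3S)-2-[2-(allyloxy)-6-methoxy-4-(methoxymethoxy)phenyl]-6-(methoxymethoxy)-2,3-dihydrobenzofuran-3-carboxylate | COC(=O)[C@H]1c2ccc(OCOC)cc2O[C@H]1c1c(OC)cc(OCOC)cc1OCC=C | intermediate
13 | [(2R,3R)-2-[2-(allyloxy)-6-methoxy-4-(methoxymethoxy)phenyl]-6-(methoxymethoxy)-2,3-dihydrobenzofuran-3-yl]methanol | OC[C@H]1c2ccc(OCOC)cc2O[C@H]1c1c(OC)cc(OCOC)cc1OCC=C | intermediate
14 | 2-[(2R,3R)-3-(hydroxymethyl)-6-(methoxymethoxy)-2,3-dihydrobenzofuran-2-yl]-3-methoxy-5-(methoxymethoxy)phenol | OC[C@H]1c2ccc(OCOC)cc2O[C@H]1c1c(OC)cc(OCOC)cc1O | intermediate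
15 | (6aR,11aR)-1-methoxy-3,9-bis(methoxymethoxy)pterocarpan | C1[C@H]2c3ccc(OCOC)cc3O[C@H]2c2c(OC)cc(OCOC)cc2O1 | intermediate
16 | 2-[(3R)-5-methoxy-7-(methoxymethoxy)chroman-3-yl]-5-(methoxymethoxy)phenol | COc1cc(OCOC)cc2c1C[C@H](c1ccc(OCOC)cc1O)CO2 | intermediate
17 | 3-chloro-3-methylbut-1-yne | C#CC(C)(C)Cl | starting material
18 | (3R)-5-methoxy-7-(methoxymethoxy)-3-{4-(methoxymethoxy)-2-[(2-methylbut-3-yn-2-yl)oxy]phenyl}chromane | COc1cc(OCOC)cc2c1C[C@H](c1ccc(OCOC)cc1OC(C)(C)C#C)CO2 | intermediate
19 | 8-[(3R)-5-methoxy-7-(methoxymethoxy)chroman-3-yl]-5-(methoxymethoxy)-2,2-dimethyl-2H-chromene | COc1cc(OCOC)cc2c1C[C@H](c1ccc(OCOC)c3c1OC(C)(C)C=C3)CO2 | intermediate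
20 | 8-[(3R)-7-hydroxy-5-methoxychroman-3-yl]-2,2-dimethyl-2H-chromen-5-ol | COc1cc(O)cc2c1C[C@H](c1ccc(O)c3c1OC(C)(C)C=C3)CO2 | target

Total step count: 17. Longest linear sequence: 14 steps (5 to 20, steps 4–17).

Steps most likely to fail

Step 10. The carbenoid may be lost to dimerisation or to addition to the allyl alkene and the electron-rich ring A. At the hindered, strongly donor-stabilised C4 the insertion may also turn stepwise (hydride transfer, then ion-pair collapse), which would erode cis- and enantioselectivity. The fallback uses no carbenoid and sets C3 by asymmetric hydrogenation. It sets out from lactone 3 and salicylaldehyde 7, which are condensed (Et3N, EtOH, reflux; Knoevenagel condensation followed by lactone exchange) to 3-[2-hydroxy-4-(methoxymethoxy)phenyl]-5-methoxy-7-(methoxymethoxy)-2H-chromen-2-one F1. Benzylation of the free phenol (BnBr, K2CO3, acetone) gives 3-[2-(benzyloxy)-4-(methoxymethoxy)phenyl]-5-methoxy-7-(methoxymethoxy)-2H-chromen-2-one F2. DIBAL-H (CH2Cl2, −78 °C) reduces the lactone to 2-[(1Z)-2-[2-(benzyloxy)-4-(methoxymethoxy)phenyl]-3-hydroxyprop-1-en-1-yl]-3-methoxy-5-(methoxymethoxy)phenol F3. Mitsunobu closure (PPh3, DIAD, THF) gives 3-[2-(benzyloxy)-4-(methoxymethoxy)phenyl]-5-methoxy-7-(methoxymethoxy)-2H-chromene F4. Hydrogenation of this cyclic trisubstituted alkene with [Ir(cod)(t-Bu-PHOX)]BArF (monovalent iridium; BArF = tetrakis[3,5-bis(trifluoromethyl)phenyl]borate; ligand enantiomer chosen to deliver 3R; H2, CH2Cl2) gives (3R)-3-[2-(benzyloxy)-4-(methoxymethoxy)phenyl]-5-methoxy-7-(methoxymethoxy)chromane F5. H2 over Pd/C then removes the benzyl group, and the route is rejoined at 16.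

Step 8. The oxyphosphonium ion of the trioxygenated benzyl alcohol may ionise before the phenol attacks, which would lead to C-benzylation of ring B, capture by the hydrazide or self-condensation. The fallback is a two-stage Williamson etherification under basic conditions, where the phenoxide reacts at oxygen. It sets out from 9, which with MsCl, i-Pr2NEt and LiCl (THF, −20 °C) is converted into 1-(allyloxy)-2-(chloromethyl)-3-methoxy-5-(methoxymethoxy)benzene F6. This chloride is not stored but transferred cold into the caesium phenoxide of 4 (Cs2CO3, DMF, 0 °C), and the route is rejoined at 10.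

Step 4. With one equivalent of electrophile the alkylation may not stop cleanly at the 4-oxygen; bis-ether formation and C-alkylation of the phloroglucinol nucleus are the likely side processes. The fallback fixes the regiochemistry by chelation instead of stoichiometry. It sets out from 5, which with MOMCl (2.2 equiv) and i-Pr2NEt is protected at every hydroxyl except one hydrogen-bonded ortho OH, giving 2-hydroxy-4,6-bis(methoxymethoxy)benzaldehyde F7. MeI and K2CO3 in DMF then give 2-methoxy-4,6-bis(methoxymethoxy)benzaldehyde F8. Brief treatment with dilute HCl in MeOH–THF (or MgBr2·OEt2) preferentially removes the MOM group ortho to the formyl group, whose departure the carbonyl assists, and the route is rejoined at 7.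

Further compounds

F1 | step 10 | 3-[2-hydroxy-4-(methoxymethoxy)phenyl]-5-methoxy-7-(methoxymethoxy)-2H-chromen-2-one | COc1cc(OCOC)cc2OC(=O)C(=Cc12)c1ccc(OCOC)cc1O
F2 | step 10 | 3-[2-(benzyloxy)-4-(methoxymethoxy)phenyl]-5-methoxy-7-(methoxymethoxy)-2H-chromen-2-one | COc1cc(OCOC)cc2OC(=O)C(=Cc12)c1ccc(OCOC)cc1OCc1ccccc1
F3 | step 10 | 2-[(1Z)-2-[2-(benzyloxy)-4-(methoxymethoxy)phenyl]-3-hydroxyprop-1-en-1-yl]-3-methoxy-5-(methoxymethoxy)phenol | OC/C(=C\c1c(O)cc(OCOC)cc1OC)c1ccc(OCOC)cc1OCc1ccccc1
F4 | step 10 | 3-[2-(benzyloxy)-4-(methoxymethoxy)phenyl]-5-methoxy-7-(methoxymethoxy)-2H-chromene | COc1cc(OCOC)cc2OCC(=Cc12)c1ccc(OCOC)cc1OCc1ccccc1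
F5 | step 10 | (3R)-3-[2-(benzyloxy)-4-(methoxymethoxy)phenyl]-5-methoxy-7-(methoxymethoxy)chromane | COc1cc(OCOC)cc2c1C[C@H](c1ccc(OCOC)cc1OCc1ccccc1)CO2
F6 | step 8 | 1-(allyloxy)-2-(chloromethyl)-3-methoxy-5-(methoxymethoxy)benzene | C=CCOc1cc(OCOC)cc(OC)c1CCl
F7 | step 4 | 2-hydroxy-4,6-bis(methoxymethoxy)benzaldehyde | COCOc1cc(O)c(C=O)c(OCOC)c1
F8 | step 4 | 2-methoxy-4,6-bis(methoxymethoxy)benzaldehyde | COCOc1cc(OC)c(C=O)c(OCOC)c1
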